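Everything rests on cutting the cyclohexene ring (C1 carries the chain, C2 the methyl group, C6 the two methyls) across C4–C5 and C6–C1, the two bonds opposite its C2=C3 olefin, so that C1–C4 come from a farnesol-derived 2-silyloxy diene and C5–C6 from dimethyl methylenemalonate. One copper–bis(oxazoline)-catalysed cycloaddition should form both bonds, close the only ring, set the lone stereocenter at C1 and leave an enol silane that fixes the C2=C3 olefin; the twin esters on C6 later become the gem-dimethyl pair. The precursor is an (E,E,E)-tetraene with a triethylsilyl enol ether at one end and a TBS-protected allylic alcohol at the other; the linoleate is attached last.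

Key step: step 7

Remark: ylide 7 is treated as a purchasable reagent; the spatial arrangement at the ring stereocenter is the same from 13 to 22, and its descriptor reads R in diester 13 (and in F2) and S elsewhere only because the CIP ranking of the two neighbouring ring carbons changes.

Step 1
Reactants: 1 (2E,6E)-farnesol
Product: 2 tert-butyldimethyl{[(2E,6E)-3,7,11-trimethyldodeca-2,6,10-trien-1-yl]oxy}silane
Conditions: TBSCl, imidazole, DMF, 0 °C → rt
Reagents that add atoms: tert-butyldimethylsilyl chloride, CC(C)(C)[Si](C)(C)Cl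
Why: Imidazole-promoted silylation of a primary allylic alcohol is a standard protection that leaves the three trisubstituted olefins and their geometry untouched.

Step 2
Reactants: 2 tert-butyldimethyl{[(2E,6E)-3,7,11-trimethyldodeca-2,6,10-trien-1-yl]oxy}silane
Product: 4 3-[(3E,7E)-9-(tert-butyldimethylsilyloxy)-3,7-dimethylnona-3,7-dien-1-yl]-2,2-dimethyloxirane (racemic), via bromohydrin 3 (not isolated)
Conditions: NBS, THF/H2O, 0 °C; then K2CO3, MeOH, rt
Reagents that add atoms: N-bromosuccinimide, O=C1CCC(=O)N1Br (bromine, carried only by 3); water, O (the oxygen of the epoxide)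
Why: Bromohydrin formation in aqueous THF is selective for the terminal isopropylidene olefin of farnesyl derivatives, water opening the bromonium ion at the tertiary carbon, and carbonate then closes the epoxide by intramolecular Williamson displacement; the racemic epoxide carbon is excised in step 3.

Step 3
Reactants: 4 3-[(3E,7E)-9-(tert-butyldimethylsilyloxy)-3,7-dimethylnona-3,7-dien-1-yl]-2,2-dimethyloxirane
Product: 6 (4E,8E)-10-(tert-butyldimethylsilyloxy)-4,8-dimethyldeca-4,8-dienal, via diol 5 (not isolated)
Conditions: H5IO6, THF/Et2O, 0 °C, short reaction time; aq. NaHCO3 quench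
Reagents that add atoms: water, O (enters diol 5 as the tertiary hydroxyl and leaves again in acetone, so none of it remains in 6)
Why: Periodic acid hydrates the trisubstituted epoxide at its tertiary carbon and cleaves the resulting vicinal diol through a cyclic periodate ester (Malaprade cleavage), releasing acetone and the aldehyde, while the brief cold exposure spares the TBS ether and the olefins.

Step 4
Reactants: 6 (4E,8E)-10-(tert-butyldimethylsilyloxy)-4,8-dimethyldeca-4,8-dienal; 7 3-(triphenylphosphoranylidene)butan-2-one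
Product: 8 (3E,7E,11E)-13-(tert-butyldimethylsilyloxy)-3,7,11-trimethyltrideca-3,7,11-trien-2-one
Conditions: toluene, 100 °C
Reagents that add atoms: none
Why: Wittig olefination with a ketone-stabilised, α-methylated ylide is under thermodynamic control and should give the (E)-trisubstituted enone under neutral conditions; any minor (Z)-isomer would be removed by chromatography and would in any case be unreactive as a diene.

Step 5
Reactants: 8 (3E,7E,11E)-13-(tert-butyldimethylsilyloxy)-3,7,11-trimethyltrideca-3,7,11-trien-2-one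
Product: 10 tert-butyldimethyl{[(2E,6E,10E)-3,7,11-trimethyl-12-(triethylsilyloxy)trideca-2,6,10,12-tetraen-1-yl]oxy}silane, via lithium dienolate 9 (not isolated)
Conditions: LiN(i-Pr)2, THF, −78 °C; then TESCl, −78 → 0 °C
Reagents that add atoms: chlorotriethylsilane, CC[Si](Cl)(CC)CC
Why: The hindered lithium amide removes a proton from the acetyl methyl group under kinetic control (α′- and not γ-deprotonation), and O-silylation of the cross-conjugated dienolate gives the 2-silyloxy diene without disturbing the (E)-olefin.

Step 6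
Reactants: 11 dimethyl malonate
Product: 12 dimethyl methylenemalonate
Conditions: (CH2O)n, Cu(OAc)2 (cat.), KOAc (cat.), AcOH, 100 °C; distilled under reduced pressure and used at once
Reagents that add atoms: paraformaldehyde (as formaldehyde), C=O
Why: Knoevenagel condensation of the malonate with formaldehyde and loss of water gives the methylenemalonate, which is distilled immediately before use because it polymerises on standing.

Step 7
Reactants: 10 tert-butyldimethyl{[(2E,6E,10E)-3,7,11-trimethyl-12-(triethylsilyloxy)trideca-2,6,10,12-tetraen-1-yl]oxy}silane; 12 dimethyl methylenemalonate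
Product: 13 dimethyl (2R)-2-[(3E,7E)-9-(tert-butyldimethylsilyloxy)-3,7-dimethylnona-3,7-dien-1-yl]-3-methyl-4-(triethylsilyloxy)cyclohex-3-ene-1,1-dicarboxylate
Conditions: Cu(OTf)2 (10 mol %), t-Bu-box [2,2'-(propane-2,2-diyl)bis(4-tert-butyl-4,5-dihydrooxazole), 11 mol %; the enantiomer that delivers the (2R) product], 4 Å MS, CH2Cl2, −78 → −40 °C, slow addition of 12 (1.3 equiv); Et3N quench, Et3N-deactivated silica
Reagents that add atoms: none
Why: Proposed new method: divalent copper, held by the twofold-symmetric bis(oxazoline), chelates both ester carbonyls of 12; the CH2 terminus of the enol silane of 10 (ring C4) adds to the methylene carbon of 12 (C5) and the copper-bound malonate carbon (C6) then bonds to the chain-bearing diene terminus (C1), either as the late stage of one asynchronous [4+2] event or as a Michael closure of a short-lived silyloxyallyl cation–copper malonate pair, which leaves the silyl group on the C2=C3 enol ether and frees the catalyst. The closest known reaction types are Lewis-acid-promoted Diels–Alder reactions of 2-silyloxy dienes and Cu(OTf)2–bis(oxazoline)-catalysed Mukaiyama–Michael additions of enol silanes to alkylidene malonates. The cyclohexene ring is closed by the C6–C1 bond, suprafacially on both partners if concerted and in a 6-endo-trig sense if stepwise. The only new stereocenter, C1, is controlled by the ligand: the two faces of chelated 12 are equivalent by symmetry, so the tert-butyl groups decide which face of the (E)-diene can lie over the malonate plane, and first experiments would show which ligand antipode furnishes 13. The step needs regioselectivity, secured by the silyloxy group at C3 and the alkyl group at C1, which both make C4 the nucleophilic end so that C6 ends up next to the chain; it has no endo/exo question because the two esters are identical; and it needs chemoselectivity over the two isolated trisubstituted olefins, secured by the far higher nucleophilicity of the enol silane together with slow addition of 12 at low temperature.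

Step 8
Reactants: 13 dimethyl (2R)-2-[(3E,7E)-9-(tert-butyldimethylsilyloxy)-3,7-dimethylnona-3,7-dien-1-yl]-3-methyl-4-(triethylsilyloxy)cyclohex-3-ene-1,1-dicarboxylate
Product: 14 {(2S)-2-[(3E,7E)-9-(tert-butyldimethylsilyloxy)-3,7-dimethylnona-3,7-dien-1-yl]-3-methyl-4-(triethylsilyloxy)cyclohex-3-ene-1,1-diyl}dimethanol
Conditions: LiAlH4, Et2O, 0 °C; Na2SO4·10H2O quench
Reagents that add atoms: none
Why: LiAlH4 reduces both esters to primary alcohols while silyl enol ethers, silyl ethers and isolated alkenes are inert to it at 0 °C; the esters are removed before any enolate is generated because an enolate of 13 could expel the malonate carbon by retro-Michael ring opening.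

Step 9
Reactants: 14 {(2S)-2-[(3E,7E)-9-(tert-butyldimethylsilyloxy)-3,7-dimethylnona-3,7-dien-1-yl]-3-methyl-4-(triethylsilyloxy)cyclohex-3-ene-1,1-diyl}dimethanol
Product: 15 {(2S)-2-[(3E,7E)-9-(tert-butyldimethylsilyloxy)-3,7-dimethylnona-3,7-dien-1-yl]-3-methyl-4-(triethylsilyloxy)cyclohex-3-ene-1,1-diyl}bis(methylene) dimethanesulfonate
Conditions: MsCl, Et3N, CH2Cl2, −20 → 0 °C
Reagents that add atoms: methanesulfonyl chloride, CS(=O)(=O)Cl
Why: Sulfene-mediated mesylation of the two neopentyl primary alcohols is fast under basic conditions that leave the enol silane and the TBS ether intact.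

Step 10
Reactants: 15 {(2S)-2-[(3E,7E)-9-(tert-butyldimethylsilyloxy)-3,7-dimethylnona-3,7-dien-1-yl]-3-methyl-4-(triethylsilyloxy)cyclohex-3-ene-1,1-diyl}bis(methylene) dimethanesulfonate
Product: 16 tert-butyldimethyl{[(2E,6E)-3,7-dimethyl-9-[(1S)-2,6,6-trimethyl-3-(triethylsilyloxy)cyclohex-2-en-1-yl]nona-2,6-dien-1-yl]oxy}silane
Conditions: LiEt3BH (excess), THF, 0 → 50 °C; H2O quench, pentane extraction, Et3N-deactivated silica
Reagents that add atoms: none
Why: LiEt3BH is the most powerful hydride nucleophile for SN2 displacement at neopentyl carbon and should turn each CH2OMs group into CH3, making the former malonate carbon the gem-dimethyl carbon C6 while enol silane, TBS ether and alkenes stay untouched.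

Step 11
Reactants: 16 tert-butyldimethyl{[(2E,6E)-3,7-dimethyl-9-[(1S)-2,6,6-trimethyl-3-(triethylsilyloxy)cyclohex-2-en-1-yl]nona-2,6-dien-1-yl]oxy}silane
Product: 18 (3S)-3-[(3E,7E)-9-(tert-butyldimethylsilyloxy)-3,7-dimethylnona-3,7-dien-1-yl]-2,4,4-trimethylcyclohex-1-en-1-yl trifluoromethanesulfonate, via lithium enolate 17 (not isolated)
Conditions: MeLi, THF, 0 °C → rt; then N-(5-chloropyridin-2-yl)triflimide, −78 → 0 °C; aq. NH4Cl
Reagents that add atoms: N-(5-chloropyridin-2-yl)-1,1,1-trifluoro-N-(trifluoromethylsulfonyl)methanesulfonamide, FC(F)(F)S(=O)(=O)N(c1ccc(Cl)cn1)S(=O)(=O)C(F)(F)F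
Why: MeLi attacks silicon and releases the tetrasubstituted lithium enolate regiospecifically (harmless now that no leaving group sits β to it), and O-sulfonylation by the reactive N-pyridyl triflimide at low temperature traps it as the enol triflate before proton transfer can move the double bond; C1 has no acidic hydrogen and keeps its configuration.

Step 12
Reactants: 18 (3S)-3-[(3E,7E)-9-(tert-butyldimethylsilyloxy)-3,7-dimethylnona-3,7-dien-1-yl]-2,4,4-trimethylcyclohex-1-en-1-yl trifluoromethanesulfonate
Product: 19 tert-butyldimethyl{[(2E,6E)-3,7-dimethyl-9-[(1S)-2,6,6-trimethylcyclohex-2-en-1-yl]nona-2,6-dien-1-yl]oxy}silane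
Conditions: Pd(OAc)2 (5 mol %), PPh3, Bu3N, HCO2H, DMF, 60 °C
Reagents that add atoms: none
Why: Oxidative addition of zerovalent palladium to the alkenyl triflate, exchange of triflate for formate, decarboxylation to the palladium hydride and reductive elimination replace OTf by H without moving the olefin (palladium-catalysed formate reduction of enol triflates), leaving the ring C2=C3 double bond.

Step 13
Reactants: 19 tert-butyldimethyl{[(2E,6E)-3,7-dimethyl-9-[(1S)-2,6,6-trimethylcyclohex-2-en-1-yl]nona-2,6-dien-1-yl]oxy}silane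
Product: 20 (2E,6E)-3,7-dimethyl-9-[(1S)-2,6,6-trimethylcyclohex-2-en-1-yl]nona-2,6-dien-1-ol
Conditions: TBAF, THF, 0 °C → rt
Reagents that add atoms: none
Why: Fluoride cleaves the primary TBS ether under non-acidic conditions, which avoids acid-induced migration of the ring olefin into conjugation with C1 and ionisation of the allylic alcohol.

Step 14
Reactants: 20 (2E,6E)-3,7-dimethyl-9-[(1S)-2,6,6-trimethylcyclohex-2-en-1-yl]nona-2,6-dien-1-ol; 21 linoleic acid
Product: 22 (2E,6E)-3,7-dimethyl-9-[(1S)-2,6,6-trimethylcyclohex-2-en-1-yl]nona-2,6-dien-1-yl (9Z,12Z)-octadeca-9,12-dienoate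
Conditions: DCC, DMAP (cat.), CH2Cl2, 0 °C → rt, argon, dark
Reagents that add atoms: none
Why: Steglich esterification (carbodiimide activation with DMAP as acyl-transfer catalyst) acylates the primary allylic alcohol at room temperature without isomerising the skipped (Z,Z)-diene of the acid.

Compound list
1 | (2E,6E)-farnesol | CC(C)=CCC/C(C)=C/CC/C(C)=C/CO | starting material
2 | tert-butyldimethyl{[(2E,6E)-3,7,11-trimethyldodeca-2,6,10-trien-1-yl]oxy}silane | CC(C)=CCC/C(C)=C/CC/C(C)=C/CO[Si](C)(C)C(C)(C)C | intermediate
3 | (6E,10E)-3-bromo-12-(tert-butyldimethylsilyloxy)-2,6,10-trimethyldodeca-6,10-dien-2-ol (racemic bromohydrin, formed in the flask) | CC(C)(O)C(Br)CC/C(C)=C/CC/C(C)=C/CO[Si](C)(C)C(C)(C)C | intermediate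
4 | 3-[(3E,7E)-9-(tert-butyldimethylsilyloxy)-3,7-dimethylnona-3,7-dien-1-yl]-2,2-dimethyloxirane (racemic) | CC1(C)OC1CC/C(C)=C/CC/C(C)=C/CO[Si](C)(C)C(C)(C)C | intermediate
5 | (6E,10E)-12-(tert-butyldimethylsilyloxy)-2,6,10-trimethyldodeca-6,10-diene-2,3-diol (racemic diol, formed in the flask) | CC(C)(O)C(O)CC/C(C)=C/CC/C(C)=C/CO[Si](C)(C)C(C)(C)C | intermediate
6 | (4E,8E)-10-(tert-butyldimethylsilyloxy)-4,8-dimethyldeca-4,8-dienal | O=CCC/C(C)=C/CC/C(C)=C/CO[Si](C)(C)C(C)(C)C | intermediate
7 | 3-(triphenylphosphoranylidene)butan-2-one | CC(=O)C(C)=P(c1ccccc1)(c1ccccc1)c1ccccc1 | starting material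
8 | (3E,7E,11E)-13-(tert-butyldimethylsilyloxy)-3,7,11-trimethyltrideca-3,7,11-trien-2-one | CC(=O)/C(C)=C/CC/C(C)=C/CC/C(C)=C/CO[Si](C)(C)C(C)(C)C | intermediate
9 | lithium (3E,7E,11E)-13-(tert-butyldimethylsilyloxy)-3,7,11-trimethyltrideca-1,3,7,11-tetraen-2-olate (formed in the flask) | [Li+].C=C([O-])/C(C)=C/CC/C(C)=C/CC/C(C)=C/CO[Si](C)(C)C(C)(C)C | intermediate
10 | tert-butyldimethyl{[(2E,6E,10E)-3,7,11-trimethyl-12-(triethylsilyloxy)trideca-2,6,10,12-tetraen-1-yl]oxy}silane | C=C(O[Si](CC)(CC)CC)/C(C)=C/CC/C(C)=C/CC/C(C)=C/CO[Si](C)(C)C(C)(C)C | intermediate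
11 | dimethyl malonate | COC(=O)CC(=O)OC | starting material
12 | dimethyl methylenemalonate | C=C(C(=O)OC)C(=O)OC | intermediate
13 | dimethyl (2R)-2-[(3E,7E)-9-(tert-butyldimethylsilyloxy)-3,7-dimethylnona-3,7-dien-1-yl]-3-methyl-4-(triethylsilyloxy)cyclohex-3-ene-1,1-dicarboxylate | CC(C)(C)[Si](C)(C)OC/C=C(\C)CC/C=C(\C)CC[C@@H]1C(C)=C(O[Si](CC)(CC)CC)CCC1(C(=O)OC)C(=O)OC | intermediate
14 | {(2S)-2-[(3E,7E)-9-(tert-butyldimethylsilyloxy)-3,7-dimethylnona-3,7-dien-1-yl]-3-methyl-4-(triethylsilyloxy)cyclohex-3-ene-1,1-diyl}dimethanol | CC(C)(C)[Si](C)(C)OC/C=C(\C)CC/C=C(\C)CC[C@@H]1C(C)=C(O[Si](CC)(CC)CC)CCC1(CO)CO | intermediate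
15 | {(2S)-2-[(3E,7E)-9-(tert-butyldimethylsilyloxy)-3,7-dimethylnona-3,7-dien-1-yl]-3-methyl-4-(triethylsilyloxy)cyclohex-3-ene-1,1-diyl}bis(methylene) dimethanesulfonate | CC(C)(C)[Si](C)(C)OC/C=C(\C)CC/C=C(\C)CC[C@@H]1C(C)=C(O[Si](CC)(CC)CC)CCC1(COS(C)(=O)=O)COS(C)(=O)=O | intermediate
16 | tert-butyldimethyl{[(2E,6E)-3,7-dimethyl-9-[(1S)-2,6,6-trimethyl-3-(triethylsilyloxy)cyclohex-2-en-1-yl]nona-2,6-dien-1-yl]oxy}silane | CC(C)(C)[Si](C)(C)OC/C=C(\C)CC/C=C(\C)CC[C@@H]1C(C)=C(O[Si](CC)(CC)CC)CCC1(C)C | intermediate
17 | lithium (3S)-3-[(3E,7E)-9-(tert-butyldimethylsilyloxy)-3,7-dimethylnona-3,7-dien-1-yl]-2,4,4-trimethylcyclohex-1-en-1-olate (formed in the flask) | [Li+].CC(C)(C)[Si](C)(C)OC/C=C(\C)CC/C=C(\C)CC[C@@H]1C(C)=C([O-])CCC1(C)C | intermediate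
18 | (3S)-3-[(3E,7E)-9-(tert-butyldimethylsilyloxy)-3,7-dimethylnona-3,7-dien-1-yl]-2,4,4-trimethylcyclohex-1-en-1-yl trifluoromethanesulfonate | CC(C)(C)[Si](C)(C)OC/C=C(\C)CC/C=C(\C)CC[C@@H]1C(C)=C(OS(=O)(=O)C(F)(F)F)CCC1(C)C | intermediate
19 | tert-butyldimethyl{[(2E,6E)-3,7-dimethyl-9-[(1S)-2,6,6-trimethylcyclohex-2-en-1-yl]nona-2,6-dien-1-yl]oxy}silane | CC(C)(C)[Si](C)(C)OC/C=C(\C)CC/C=C(\C)CC[C@@H]1C(C)=CCCC1(C)C | intermediate
20 | (2E,6E)-3,7-dimethyl-9-[(1S)-2,6,6-trimethylcyclohex-2-en-1-yl]nona-2,6-dien-1-ol | OC/C=C(\C)CC/C=C(\C)CC[C@@H]1C(C)=CCCC1(C)C | intermediate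
21 | linoleic acid, (9Z,12Z)-octadeca-9,12-dienoic acid | CCCCC/C=C\C/C=C\CCCCCCCC(=O)O | starting material
22 | (2E,6E)-3,7-dimethyl-9-[(1S)-2,6,6-trimethylcyclohex-2-en-1-yl]nona-2,6-dien-1-yl (9Z,12Z)-octadeca-9,12-dienoate | CCCCC/C=C\C/C=C\CCCCCCCC(=O)OC/C=C(\C)CC/C=C(\C)CC[C@@H]1C(C)=CCCC1(C)C | target

Total step count: 14. Longest linear sequence: 13 steps (1 → 22 through steps 1–5 and 7–14); step 6 is a one-step side branch.

Steps most likely to fail

Step 7, the only step without direct precedent. Facial discrimination at C1 may be poor because the stereocenter forms at the far end of the diene from the first bond, the dienophile may polymerise faster than it is captured, or the sequence may stop after the first carbon–carbon bond through silyl loss. Fallback: setting out from 10 and 12, the cycloaddition is run without any chiral catalyst in toluene at room temperature to 60 °C, relying on the high thermal dienophilicity of methylenemalonates toward 2-silyloxy dienes. This should give racemic dimethyl 2-[(3E,7E)-9-(tert-butyldimethylsilyloxy)-3,7-dimethylnona-3,7-dien-1-yl]-3-methyl-4-(triethylsilyloxy)cyclohex-3-ene-1,1-dicarboxylate F1 with the same regiochemistry. The enantiomers are then separated by preparative chiral SFC on an immobilised amylose carbamate phase, and the route is rejoined at 13.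

Step 10. Double hydride displacement at two neopentyl carbons may be sluggish or stop halfway, attack at sulfur may regenerate an alkoxide that closes an oxetane, and prolonged heating with hydride may strip the enol silane and with it the record of the olefin position. Fallback: setting out from 15, Finkelstein exchange with NaI in DMF at 90–100 °C (the classical route from 2,2-disubstituted propane-1,3-diyl disulfonates to the diiodides) gives tert-butyl{[(2E,6E)-9-[(1R)-6,6-bis(iodomethyl)-2-methyl-3-(triethylsilyloxy)cyclohex-2-en-1-yl]-3,7-dimethylnona-2,6-dien-1-yl]oxy}dimethylsilane F2. Radical deiodination with Bu3SnH and AIBN in toluene at 80 °C, at a stannane concentration high enough to outrun any radical cyclisation, replaces both iodines by hydrogen and returns to 16.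

Step 11. Cleavage of the hindered triethylsilyl enol ether by MeLi may be slow, the lithium enolate may equilibrate by proton transfer so that the olefin position is no longer defined, or O-sulfonylation of the tetrasubstituted enolate may be incomplete. Fallback: setting out from 16, the enol silane is treated with nonafluorobutane-1-sulfonyl fluoride and a catalytic anhydrous fluoride source (tetrabutylammonium difluorotriphenylsilicate) in THF at 0 °C to room temperature. This exchanges silicon for sulfonyl without any stoichiometric metal enolate and gives (3S)-3-[(3E,7E)-9-(tert-butyldimethylsilyloxy)-3,7-dimethylnona-3,7-dien-1-yl]-2,4,4-trimethylcyclohex-1-en-1-yl nonafluorobutane-1-sulfonate F3. The Pd(OAc)2/PPh3/Bu3N/HCO2H reduction of step 12 applied to this nonaflate returns to the route at 19.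

Further compounds
F1 | step 7 | racemic dimethyl 2-[(3E,7E)-9-(tert-butyldimethylsilyloxy)-3,7-dimethylnona-3,7-dien-1-yl]-3-methyl-4-(triethylsilyloxy)cyclohex-3-ene-1,1-dicarboxylate | CC(C)(C)[Si](C)(C)OC/C=C(\C)CC/C=C(\C)CCC1C(C)=C(O[Si](CC)(CC)CC)CCC1(C(=O)OC)C(=O)OC
F2 | step 10 | tert-butyl{[(2E,6E)-9-[(1R)-6,6-bis(iodomethyl)-2-methyl-3-(triethylsilyloxy)cyclohex-2-en-1-yl]-3,7-dimethylnona-2,6-dien-1-yl]oxy}dimethylsilane | CC(C)(C)[Si](C)(C)OC/C=C(\C)CC/C=C(\C)CC[C@@H]1C(C)=C(O[Si](CC)(CC)CC)CCC1(CI)CI
F3 | step 11 | (3S)-3-[(3E,7E)-9-(tert-butyldimethylsilyloxy)-3,7-dimethylnona-3,7-dien-1-yl]-2,4,4-trimethylcyclohex-1-en-1-yl nonafluorobutane-1-sulfonate | CC(C)(C)[Si](C)(C)OC/C=C(\C)CC/C=C(\C)CC[C@@H]1C(C)=C(OS(=O)(=O)C(F)(F)C(F)(F)C(F)(F)C(F)(F)F)CCC1(C)C
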